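**Retrosynthetic overview**

1. Labels: the dihydrobenzofuran part is numbered O1, C2 (bears a 4-hydroxyphenyl ring), C3, C3a, C4–C7, C7a; ring B is its benzo ring; ring C is the dioxygenated ring on C3; Ca is the sp3 carbon on C4 (bears the formyl-hydroxyphenyl ring) and Cb the sp3 carbon on ring C (bears the other 4-hydroxyphenyl ring).
2. Target ⇐ O-demethylation and ArCN → ArCHO ⇐ seven-membered ring closed last by a Friedel–Crafts bond from Cb to ring C of a 4-(1,2-diarylvinyl)-2,3-dihydrobenzofuran-6-ol; Ca and Cb are set there.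
3. Key disconnection: that dihydrobenzofuranol ⇐ an acyclic hydroxy penta-1,4-diyn-3-one R–CH2–C≡C–CO–C≡C–R′. The O1–C7a bond (oxa-Michael addition) closes the dihydrofuran, then the C3a–C4 bond closes ring B.
4. Enabling feature: ring B is a resorcinol ring, with oxygen on C6 and on C7a, meta to each other. C7a, C6 and C4 therefore stand at the carbonyl level of a six-carbon polyketide chain C3a–C7a–C7–C6–C5–C4, which two alkynes and one ketone reproduce exactly; O1 is 1,5 to C7a.
5. Diynone ⇐ lithium acetylide of a C2/C3-anti alkyne (asymmetric allylboration sets C2 and C3) + an alkynyl Weinreb amide (from a 1,1-dibromoalkene). Ring order: dihydrofuran, then ring B (same step), then the seven-membered ring.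

Key step: step 13

Remark: the C=C geometry of the triarylethene unit is written as expected from step 9 but has no bearing on the outcome, because both carbons become sp3 only in step 14 under equilibrating conditions. Compounds 1, 4, 10 and 12 are taken to be purchasable.

**Route**

Step 1
Reactants: 1 3,5-dimethoxybenzaldehyde
Product: 2 rac-1-(3,5-dimethoxyphenyl)prop-2-en-1-ol
Conditions: CH2=CHMgBr, THF, −78 → 0 °C; then H2O
Reagents that add atoms: vinylmagnesium bromide C=C[Mg]Br
Why: 1,2-addition of a vinyl Grignard reagent to an aryl aldehyde; the carbinol centre is racemic and is erased in step 2.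

Step 2
Reactants: 2 rac-1-(3,5-dimethoxyphenyl)prop-2-en-1-ol
Product: 3 2-[(2E)-3-(3,5-dimethoxyphenyl)prop-2-en-1-yl]-4,4,5,5-tetramethyl-1,3,2-dioxaborolane
Conditions: B2pin2, Pd(MeCN)4(BF4)2 (5 mol%), p-TsOH (5 mol%), DMSO/MeOH, 50 °C
Reagents that add atoms: bis(pinacolato)diboron CC1(C)OB(OC1(C)C)B1OC(C)(C)C(C)(C)O1
Why: palladium-catalysed borylation of an allylic alcohol goes through an η3-allylpalladium intermediate that is borylated at the unsubstituted terminus, so the conjugated linear E-allylboronate should result whatever the configuration of 2 (Miyaura-type allylic borylation).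

Step 3
Reactants: 3 2-[(2E)-3-(3,5-dimethoxyphenyl)prop-2-en-1-yl]-4,4,5,5-tetramethyl-1,3,2-dioxaborolane; 4 4-methoxybenzaldehyde
Product: 5 (1S,2R)-2-(3,5-dimethoxyphenyl)-1-(4-methoxyphenyl)but-3-en-1-ol
Conditions: (S)-TRIP [(S)-3,3′-bis(2,4,6-triisopropylphenyl)-1,1′-binaphthyl-2,2′-diyl hydrogen phosphate] (5 mol%), toluene, −30 °C; then H2O
Reagents that add atoms: none
Why: chiral phosphoric acid-catalysed allylboration of an aryl aldehyde with a pinacol allylboronate; the closed chair transition state carries the E geometry of 3 into the anti relation of the carbinol (future C2) and diarylmethine (future C3) centres, and the (S)-acid bound to a boronate oxygen should select the aldehyde face that gives the 1S carbinol (its antipode is taken if the sense of induction proves opposite).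

Step 4
Reactants: 5 (1S,2R)-2-(3,5-dimethoxyphenyl)-1-(4-methoxyphenyl)but-3-en-1-ol
Product: 6 tert-butyl{[(1S,2R)-2-(3,5-dimethoxyphenyl)-1-(4-methoxyphenyl)but-3-en-1-yl]oxy}dimethylsilane
Conditions: TBSOTf, 2,6-lutidine, CH2Cl2, 0 °C
Reagents that add atoms: tert-butyldimethylsilyl trifluoromethanesulfonate CC(C)(C)[Si](C)(C)OS(=O)(=O)C(F)(F)F
Why: silylation of a hindered secondary benzylic alcohol with a silyl triflate and a non-nucleophilic base; no stereocentre is touched.

Step 5
Reactants: 6 tert-butyl{[(1S,2R)-2-(3,5-dimethoxyphenyl)-1-(4-methoxyphenyl)but-3-en-1-yl]oxy}dimethylsilane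
Product: 7 (3R,4S)-4-{[tert-butyl(dimethyl)silyl]oxy}-3-(3,5-dimethoxyphenyl)-4-(4-methoxyphenyl)butan-1-ol
Conditions: 9-BBN, THF, 0 °C → rt; then NaOH, H2O2, 0 °C
Reagents that add atoms: hydrogen peroxide OO
Why: anti-Markovnikov hydroboration of the monosubstituted alkene with 9-BBN and oxidation of the C–B bond give the primary alcohol (hydroboration–oxidation); the silyl ether and both stereocentres are inert.

Step 6
Reactants: 7 (3R,4S)-4-{[tert-butyl(dimethyl)silyl]oxy}-3-(3,5-dimethoxyphenyl)-4-(4-methoxyphenyl)butan-1-ol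
Product: 8 (3R,4S)-4-{[tert-butyl(dimethyl)silyl]oxy}-3-(3,5-dimethoxyphenyl)-4-(4-methoxyphenyl)butanal
Conditions: Dess–Martin periodinane, CH2Cl2, rt
Reagents that add atoms: none
Why: Dess–Martin oxidation stops at the aldehyde under neutral conditions, and the stereocentres (β and γ to the new carbonyl) cannot enolise.

Step 7
Reactants: 8 (3R,4S)-4-{[tert-butyl(dimethyl)silyl]oxy}-3-(3,5-dimethoxyphenyl)-4-(4-methoxyphenyl)butanal
Product: 9 tert-butyl{[(1S,2R)-2-(3,5-dimethoxyphenyl)-1-(4-methoxyphenyl)pent-4-yn-1-yl]oxy}dimethylsilane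
Conditions: MeC(O)C(N2)P(O)(OMe)2, K2CO3, MeOH, 0 °C → rt
Reagents that add atoms: dimethyl (1-diazo-2-oxopropyl)phosphonate COP(=O)(OC)C(=[N+]=[N-])C(C)=O
Why: Seyferth–Gilbert homologation in the Ohira–Bestmann version: methanolysis frees the diazomethylphosphonate anion, which adds to the aldehyde, and the derived alkylidene carbene rearranges to the terminal alkyne under conditions mild enough for the silyl ether and the β-stereocentre.

Step 8
Reactants: 10 4-(methoxymethoxy)benzaldehyde
Product: 11 1-(2,2-dibromoethenyl)-4-(methoxymethoxy)benzene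
Conditions: CBr4, PPh3, CH2Cl2, 0 °C
Reagents that add atoms: carbon tetrabromide BrC(Br)(Br)Br
Why: dibromoolefination of an aryl aldehyde with the ylide from CBr4 and PPh3 (first stage of the Corey–Fuchs sequence); the acetal-type phenol protecting group tolerates the neutral conditions.

Step 9
Reactants: 11 1-(2,2-dibromoethenyl)-4-(methoxymethoxy)benzene; 12 (5-cyano-2-methoxyphenyl)boronic acid
Product: 14 4-methoxy-3-{(1E)-1-[4-(methoxymethoxy)phenyl]-4-[tri(propan-2-yl)silyl]but-1-en-3-yn-2-yl}benzonitrile, via bromoenyne 13 (not isolated)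
Conditions: HC≡CSi(i-Pr)3, PdCl2(dppf) (5 mol%), CuI (5 mol%), i-Pr2NH, toluene, rt; then 12, K3PO4, H2O, 80 °C
Reagents that add atoms: ethynyltri(propan-2-yl)silane C#C[Si](C(C)C)(C(C)C)C(C)C
Why: site-selective Sonogashira coupling of a 1,1-dibromoalkene at the bromide trans to the aryl group (faster oxidative addition at the less hindered C–Br bond), followed in the same flask by Suzuki–Miyaura coupling of the remaining bromide; both couplings retain the alkene geometry.

Step 10
Reactants: 14 4-methoxy-3-{(1E)-1-[4-(methoxymethoxy)phenyl]-4-[tri(propan-2-yl)silyl]but-1-en-3-yn-2-yl}benzonitrile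
Product: 15 4-methoxy-3-{(1Z)-1-[4-(methoxymethoxy)phenyl]but-1-en-3-yn-2-yl}benzonitrile
Conditions: Bu4NF, THF, 0 °C; then H2O
Reagents that add atoms: none
Why: fluoride cleaves the alkynyl C–Si bond; nitrile, aryl methyl ether and methoxymethyl ether are inert (the E/Z label changes only through the priority rules).

Step 11
Reactants: 15 4-methoxy-3-{(1Z)-1-[4-(methoxymethoxy)phenyl]but-1-en-3-yn-2-yl}benzonitrile
Product: 16 (4Z)-4-(5-cyano-2-methoxyphenyl)-N-methoxy-5-[4-(methoxymethoxy)phenyl]-N-methylpent-4-en-2-ynamide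
Conditions: LiN(SiMe3)2, THF, −78 °C; then ClC(O)N(OMe)Me, −78 → 0 °C
Reagents that add atoms: N-methoxy-N-methylcarbamoyl chloride CON(C)C(Cl)=O
Why: deprotonation of the terminal alkyne with a non-nucleophilic amide base (which spares the aryl nitrile) and acylation of the lithium acetylide with the carbamoyl chloride give the alkynyl Weinreb amide.

Step 12
Reactants: 9 tert-butyl{[(1S,2R)-2-(3,5-dimethoxyphenyl)-1-(4-methoxyphenyl)pent-4-yn-1-yl]oxy}dimethylsilane; 16 (4Z)-4-(5-cyano-2-methoxyphenyl)-N-methoxy-5-[4-(methoxymethoxy)phenyl]-N-methylpent-4-en-2-ynamide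
Product: 17 3-[(1Z,9R,10S)-10-{[tert-butyl(dimethyl)silyl]oxy}-9-(3,5-dimethoxyphenyl)-10-(4-methoxyphenyl)-1-[4-(methoxymethoxy)phenyl]-5-oxodec-1-ene-3,6-diyn-2-yl]-4-methoxybenzonitrile
Conditions: n-BuLi, THF, −78 °C (on 9); then 16, −78 → −30 °C; then H2O
Reagents that add atoms: none
Why: a lithium acetylide adds once to a Weinreb amide because the chelated tetrahedral intermediate survives until work-up, which should give the cross-conjugated diynone without attack on the nitrile at low temperature.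

Step 13
Reactants: 17 3-[(1Z,9R,10S)-10-{[tert-butyl(dimethyl)silyl]oxy}-9-(3,5-dimethoxyphenyl)-10-(4-methoxyphenyl)-1-[4-(methoxymethoxy)phenyl]-5-oxodec-1-ene-3,6-diyn-2-yl]-4-methoxybenzonitrile
Product: 21 3-{(Z)-1-[(2S,3S)-3-(3,5-dimethoxyphenyl)-6-hydroxy-2-(4-methoxyphenyl)-2,3-dihydro-1-benzofuran-4-yl]-2-[4-(methoxymethoxy)phenyl]ethenyl}-4-methoxybenzonitrile, via hydroxy diynone 18 (not isolated), via ylidene oxolane 19 (not isolated), via cyclohexadienone 20 (not isolated)
Conditions: Bu4NF (3 equiv), THF, 0 → 45 °C; then H2O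
Reagents that add atoms: none
Why: Proposed new method: fluoride frees the C2 alkoxide, which adds to the β-carbon of the nearer ynone arm (5-exo-dig oxa-Michael addition), forming the O1–C7a bond and closing the dihydrofuran ring as the vinylogous ester 19; fluoride or alkoxide then removes a γ-proton from the ring CH2 (the later C3a), the dienolate attacks the β-carbon of the second ynone arm (6-endo-dig Michael addition, the C3a–C4 bond), and the cross-conjugated cyclohexadienone 20 tautomerises to the phenol, so that ring B is built from six acyclic carbons. The closest known reactions are the double hetero-Michael conversion of penta-1,4-diyn-3-ones into 4-pyranones and 4-pyridinones, the base-mediated [5+1] benzannulation of such diynones with C–H acids, and the aldol aromatisation of polyketide-type triketones; the tandem with a tethered alkoxide and an unactivated γ-methylene as the carbon nucleophile has not been described. No stereocentre is created: C2 and C3 come unchanged from 5 (the C2–O bond is never broken and C3–H is not acidic), and the transient sp3 centre C3a of 20 is lost on enolisation. The step needs attack of the alkoxide on the proximal alkyne (a five-membered ring against a nine-membered ring through the distal arm, β- against α-carbon by the polarisation of the ynone) and C–C bond formation from the γ-carbon (the α-carbon could only give a four-membered ring); the E and Z isomers of 19 converge because the dienolate rotates about the former double bond. Aromatisation is the driving force, and the 2,3-trans arrangement carried in is also the thermodynamically preferred one.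

Step 14
Reactants: 21 3-{(Z)-1-[(2S,3S)-3-(3,5-dimethoxyphenyl)-6-hydroxy-2-(4-methoxyphenyl)-2,3-dihydro-1-benzofuran-4-yl]-2-[4-(methoxymethoxy)phenyl]ethenyl}-4-methoxybenzonitrile
Product: 23 3-[(1S,8S,9R,16S)-12-hydroxy-8-(4-hydroxyphenyl)-4,6-dimethoxy-16-(4-methoxyphenyl)-15-oxatetracyclo[8.6.1.0(2,7).0(14,17)]heptadeca-2(7),3,5,10(17),11,13-hexaen-9-yl]-4-methoxybenzonitrile, via free phenol 22 (not isolated)
Conditions: p-TsOH·H2O, MeOH/CH2Cl2, 45 °C
Reagents that add atoms: none
Why: acid first removes the methoxymethyl group by trans-acetalisation, and the 4-hydroxystilbene-type alkene is then protonated at Ca (the carbon remote from the phenol) to a quinone-methide-like cation at Cb that alkylates ring C ortho and para to its methoxy groups (seven-membered ring by intramolecular Friedel–Crafts hydroarylation, as known for 4-hydroxystyryl dihydrobenzofurans of the ε-viniferin type); Cb should be set by C3 through the transition state with its aryl group pseudo-equatorial and anti to the C3–C2 bond, and Ca, which equilibrates through the alkene, by allylic 1,3-strain in the cation (Ca–H in the cation plane, cyanoaryl ring anti to the attacking arene), giving the Ca/Cb-trans product.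

Step 15
Reactants: 23 3-[(1S,8S,9R,16S)-12-hydroxy-8-(4-hydroxyphenyl)-4,6-dimethoxy-16-(4-methoxyphenyl)-15-oxatetracyclo[8.6.1.0(2,7).0(14,17)]heptadeca-2(7),3,5,10(17),11,13-hexaen-9-yl]-4-methoxybenzonitrile
Product: 24 3-[(1S,8S,9R,16S)-12-hydroxy-8-(4-hydroxyphenyl)-4,6-dimethoxy-16-(4-methoxyphenyl)-15-oxatetracyclo[8.6.1.0(2,7).0(14,17)]heptadeca-2(7),3,5,10(17),11,13-hexaen-9-yl]-4-methoxybenzaldehyde
Conditions: i-Bu2AlH (5 equiv), CH2Cl2, −78 → 0 °C; then aq. HCl
Reagents that add atoms: water O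
Why: partial reduction of the aryl nitrile by i-Bu2AlH stops at the N-aluminio aldimine, which is hydrolysed to the aldehyde on work-up; the excess reagent allows for the two phenols.

Step 16
Reactants: 24 3-[(1S,8S,9R,16S)-12-hydroxy-8-(4-hydroxyphenyl)-4,6-dimethoxy-16-(4-methoxyphenyl)-15-oxatetracyclo[8.6.1.0(2,7).0(14,17)]heptadeca-2(7),3,5,10(17),11,13-hexaen-9-yl]-4-methoxybenzaldehyde
Product: 25 vitisinol B, 4-hydroxy-3-[(1S,8S,9R,16S)-4,6,12-trihydroxy-8,16-bis(4-hydroxyphenyl)-15-oxatetracyclo[8.6.1.0(2,7).0(14,17)]heptadeca-2(7),3,5,10(17),11,13-hexaen-9-yl]benzaldehyde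
Conditions: BBr3, CH2Cl2, −78 → 0 °C; then H2O
Reagents that add atoms: none
Why: BBr3 cleaves the four aryl methyl ethers through aryloxyboron bromides (the usual last step for methylated stilbene oligomers); the aldehyde and the four stereocentres should survive at low temperature, and the 2,3-trans dihydrobenzofuran is the thermodynamic isomer should the benzylic C–O bond ionise reversibly.

**Compound list**

1 | 3,5-dimethoxybenzaldehyde | COc1cc(C=O)cc(OC)c1 | starting material
2 | rac-1-(3,5-dimethoxyphenyl)prop-2-en-1-ol | COc1cc(cc(OC)c1)C(O)C=C | intermediate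
3 | 2-[(2E)-3-(3,5-dimethoxyphenyl)prop-2-en-1-yl]-4,4,5,5-tetramethyl-1,3,2-dioxaborolane | COc1cc(/C=C/CB2OC(C)(C)C(C)(C)O2)cc(OC)c1 | intermediate
4 | 4-methoxybenzaldehyde | COc1ccc(C=O)cc1 | starting material
5 | (1S,2R)-2-(3,5-dimethoxyphenyl)-1-(4-methoxyphenyl)but-3-en-1-ol | COc1ccc(cc1)[C@@H](O)[C@@H](c1cc(OC)cc(OC)c1)C=C | intermediate
6 | tert-butyl{[(1S,2R)-2-(3,5-dimethoxyphenyl)-1-(4-methoxyphenyl)but-3-en-1-yl]oxy}dimethylsilane | COc1ccc(cc1)[C@@H](O[Si](C)(C)C(C)(C)C)[C@@H](c1cc(OC)cc(OC)c1)C=C | intermediate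
7 | (3R,4S)-4-{[tert-butyl(dimethyl)silyl]oxy}-3-(3,5-dimethoxyphenyl)-4-(4-methoxyphenyl)butan-1-ol | COc1ccc(cc1)[C@@H](O[Si](C)(C)C(C)(C)C)[C@@H](c1cc(OC)cc(OC)c1)CCO | intermediate
8 | (3R,4S)-4-{[tert-butyl(dimethyl)silyl]oxy}-3-(3,5-dimethoxyphenyl)-4-(4-methoxyphenyl)butanal | COc1ccc(cc1)[C@@H](O[Si](C)(C)C(C)(C)C)[C@@H](c1cc(OC)cc(OC)c1)CC=O | intermediate
9 | tert-butyl{[(1S,2R)-2-(3,5-dimethoxyphenyl)-1-(4-methoxyphenyl)pent-4-yn-1-yl]oxy}dimethylsilane | COc1ccc(cc1)[C@@H](O[Si](C)(C)C(C)(C)C)[C@@H](c1cc(OC)cc(OC)c1)CC#C | intermediate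
10 | 4-(methoxymethoxy)benzaldehyde | COCOc1ccc(C=O)cc1 | starting material
11 | 1-(2,2-dibromoethenyl)-4-(methoxymethoxy)benzene | COCOc1ccc(C=C(Br)Br)cc1 | intermediate
12 | (5-cyano-2-methoxyphenyl)boronic acid | COc1ccc(C#N)cc1B(O)O | starting material
13 | {(3Z)-3-bromo-4-[4-(methoxymethoxy)phenyl]but-3-en-1-yn-1-yl}tri(propan-2-yl)silane | COCOc1ccc(cc1)/C=C(Br)/C#C[Si](C(C)C)(C(C)C)C(C)C | intermediate
14 | 4-methoxy-3-{(1E)-1-[4-(methoxymethoxy)phenyl]-4-[tri(propan-2-yl)silyl]but-1-en-3-yn-2-yl}benzonitrile | COCOc1ccc(cc1)/C=C(/C#C[Si](C(C)C)(C(C)C)C(C)C)c1cc(C#N)ccc1OC | intermediate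
15 | 4-methoxy-3-{(1Z)-1-[4-(methoxymethoxy)phenyl]but-1-en-3-yn-2-yl}benzonitrile | COCOc1ccc(cc1)/C=C(/C#C)c1cc(C#N)ccc1OC | intermediate
16 | (4Z)-4-(5-cyano-2-methoxyphenyl)-N-methoxy-5-[4-(methoxymethoxy)phenyl]-N-methylpent-4-en-2-ynamide | COCOc1ccc(cc1)/C=C(/C#CC(=O)N(C)OC)c1cc(C#N)ccc1OC | intermediate
17 | 3-[(1Z,9R,10S)-10-{[tert-butyl(dimethyl)silyl]oxy}-9-(3,5-dimethoxyphenyl)-10-(4-methoxyphenyl)-1-[4-(methoxymethoxy)phenyl]-5-oxodec-1-ene-3,6-diyn-2-yl]-4-methoxybenzonitrile | COc1ccc(cc1)[C@@H](O[Si](C)(C)C(C)(C)C)[C@@H](c1cc(OC)cc(OC)c1)CC#CC(=O)C#C/C(=C/c1ccc(OCOC)cc1)c1cc(C#N)ccc1OC | intermediate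
18 | 3-[(1Z,9R,10S)-9-(3,5-dimethoxyphenyl)-10-hydroxy-10-(4-methoxyphenyl)-1-[4-(methoxymethoxy)phenyl]-5-oxodec-1-ene-3,6-diyn-2-yl]-4-methoxybenzonitrile | COc1ccc(cc1)[C@@H](O)[C@@H](c1cc(OC)cc(OC)c1)CC#CC(=O)C#C/C(=C/c1ccc(OCOC)cc1)c1cc(C#N)ccc1OC | intermediate
19 | 3-[(1Z,6E)-6-[(4R,5S)-4-(3,5-dimethoxyphenyl)-5-(4-methoxyphenyl)oxolan-2-ylidene]-1-[4-(methoxymethoxy)phenyl]-5-oxohex-1-en-3-yn-2-yl]-4-methoxybenzonitrile (the E isomer is drawn; E and Z interconvert through the dienolate) | COc1ccc(cc1)[C@H]1O/C(=C/C(=O)C#C/C(=C/c2ccc(OCOC)cc2)c2cc(C#N)ccc2OC)C[C@@H]1c1cc(OC)cc(OC)c1 | intermediate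
20 | 3-{(Z)-1-[(2S,3R)-3-(3,5-dimethoxyphenyl)-2-(4-methoxyphenyl)-6-oxo-2,3,3a,6-tetrahydro-1-benzofuran-4-yl]-2-[4-(methoxymethoxy)phenyl]ethenyl}-4-methoxybenzonitrile (keto tautomer of 21; configuration at C3a open and without consequence) | COc1ccc(cc1)[C@H]1OC2=CC(=O)C=C(/C(=C/c3ccc(OCOC)cc3)c3cc(C#N)ccc3OC)C2[C@@H]1c1cc(OC)cc(OC)c1 | intermediate
21 | 3-{(Z)-1-[(2S,3S)-3-(3,5-dimethoxyphenyl)-6-hydroxy-2-(4-methoxyphenyl)-2,3-dihydro-1-benzofuran-4-yl]-2-[4-(methoxymethoxy)phenyl]ethenyl}-4-methoxybenzonitrile | COc1ccc(cc1)[C@H]1Oc2cc(O)cc(/C(=C/c3ccc(OCOC)cc3)c3cc(C#N)ccc3OC)c2[C@@H]1c1cc(OC)cc(OC)c1 | intermediate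
22 | 3-{(Z)-1-[(2S,3S)-3-(3,5-dimethoxyphenyl)-6-hydroxy-2-(4-methoxyphenyl)-2,3-dihydro-1-benzofuran-4-yl]-2-(4-hydroxyphenyl)ethenyl}-4-methoxybenzonitrile | COc1ccc(cc1)[C@H]1Oc2cc(O)cc(/C(=C/c3ccc(O)cc3)c3cc(C#N)ccc3OC)c2[C@@H]1c1cc(OC)cc(OC)c1 | intermediate
23 | 3-[(1S,8S,9R,16S)-12-hydroxy-8-(4-hydroxyphenyl)-4,6-dimethoxy-16-(4-methoxyphenyl)-15-oxatetracyclo[8.6.1.0(2,7).0(14,17)]heptadeca-2(7),3,5,10(17),11,13-hexaen-9-yl]-4-methoxybenzonitrile | N#Cc1ccc(OC)c([C@H]2c3cc(O)cc4c3[C@H](c3cc(OC)cc(OC)c3[C@@H]2c2ccc(O)cc2)[C@@H](c2ccc(OC)cc2)O4)c1 | intermediate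
24 | 3-[(1S,8S,9R,16S)-12-hydroxy-8-(4-hydroxyphenyl)-4,6-dimethoxy-16-(4-methoxyphenyl)-15-oxatetracyclo[8.6.1.0(2,7).0(14,17)]heptadeca-2(7),3,5,10(17),11,13-hexaen-9-yl]-4-methoxybenzaldehyde | O=Cc1ccc(OC)c([C@H]2c3cc(O)cc4c3[C@H](c3cc(OC)cc(OC)c3[C@@H]2c2ccc(O)cc2)[C@@H](c2ccc(OC)cc2)O4)c1 | intermediate
25 | vitisinol B, 4-hydroxy-3-[(1S,8S,9R,16S)-4,6,12-trihydroxy-8,16-bis(4-hydroxyphenyl)-15-oxatetracyclo[8.6.1.0(2,7).0(14,17)]heptadeca-2(7),3,5,10(17),11,13-hexaen-9-yl]benzaldehyde | O=Cc1ccc(O)c([C@H]2c3cc(O)cc4c3[C@H](c3cc(O)cc(O)c3[C@@H]2c2ccc(O)cc2)[C@@H](c2ccc(O)cc2)O4)c1 | target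

**Step count**

Total: 16 steps. Longest linear sequence: 12 steps (steps 1–7, then 12–16); the second branch (steps 8–11) joins at step 12.

**Steps most likely to fail**

Step 13 (proposed new method). The oxa-Michael closure may not be followed by γ-deprotonation and carbocyclisation, or fluoride or adventitious water may add to the distal ynone arm and divert the material to pyranone-type products. The fallback is stepwise and replaces the anionic carbocyclisation by π-acid catalysis. It sets out from 17: HF·pyridine in THF removes the silyl ether, and the hydroxy diynone 18 closes (on standing or with catalytic K2CO3) to the ylidene oxolane 19 by the known 5-exo-dig oxa-Michael addition of hydroxy ynones; 19 is isolated. Ph3PAuNTf2 (monovalent gold, 5 mol%) in toluene at 60 °C then activates the remaining alkyne for 6-endo-dig attack by the enol-ether carbon C3a, a gold-catalysed enol ether–alkyne cycloaromatisation of the kind used to annulate benzene rings onto indoles and furans, and tautomerisation gives 21, where the route is rejoined. This fallback makes no compound that is absent from the list (entry F0).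

Step 14. Protonation at the wrong alkene carbon, or ionisation of the benzylic C2–O1 bond, would open paths to six- or five-membered carbocycles; methanol may intercept the cation; facial selectivity at Ca and Cb may be poor. The fallback moves the ring closure to the very end and runs it on the unprotected polyphenol, where the resorcinol ring C is far more nucleophilic. It sets out from 21: i-Bu2AlH (CH2Cl2, −78 °C) gives 3-{(Z)-1-[(2S,3S)-3-(3,5-dimethoxyphenyl)-6-hydroxy-2-(4-methoxyphenyl)-2,3-dihydro-1-benzofuran-4-yl]-2-[4-(methoxymethoxy)phenyl]ethenyl}-4-methoxybenzaldehyde F1. BBr3 (CH2Cl2, −78 → −20 °C) removes the four methyl groups and the methoxymethyl group to give 3-{(Z)-1-[(2S,3S)-3-(3,5-dihydroxyphenyl)-6-hydroxy-2-(4-hydroxyphenyl)-2,3-dihydro-1-benzofuran-4-yl]-2-(4-hydroxyphenyl)ethenyl}-4-hydroxybenzaldehyde F2. Dilute acid (HCO2H, or 0.1 M HCl in aqueous acetone) at high dilution then closes the seven-membered ring by the same Friedel–Crafts hydroarylation, and the route is rejoined at 25.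

Step 3. The γ-aryl allylboronate may react with low enantioselectivity (uncatalysed background addition) or lose diastereoselectivity through E/Z isomerisation by borotropic shift. The fallback replaces allylboron by allylchromium chemistry. It sets out from 2: PBr3 (Et2O, 0 °C, with allylic transposition) gives 1-[(1E)-3-bromoprop-1-en-1-yl]-3,5-dimethoxybenzene F3. An asymmetric Nozaki–Hiyama–Kishi allylation of 4 with F3 (CrCl2, divalent chromium, stoichiometric, with a chiral sulfonamide–oxazoline ligand and Et3N in THF; then H2O) proceeds through the chair transition state of the E-allylchromium species and should give the same anti alcohol, so the route is rejoined at 5.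

Further compounds
F0 | step 13 | none | none
F1 | step 14 | 3-{(Z)-1-[(2S,3S)-3-(3,5-dimethoxyphenyl)-6-hydroxy-2-(4-methoxyphenyl)-2,3-dihydro-1-benzofuran-4-yl]-2-[4-(methoxymethoxy)phenyl]ethenyl}-4-methoxybenzaldehyde | COc1ccc(cc1)[C@H]1Oc2cc(O)cc(/C(=C/c3ccc(OCOC)cc3)c3cc(C=O)ccc3OC)c2[C@@H]1c1cc(OC)cc(OC)c1
F2 | step 14 | 3-{(Z)-1-[(2S,3S)-3-(3,5-dihydroxyphenyl)-6-hydroxy-2-(4-hydroxyphenyl)-2,3-dihydro-1-benzofuran-4-yl]-2-(4-hydroxyphenyl)ethenyl}-4-hydroxybenzaldehyde | Oc1ccc(cc1)[C@H]1Oc2cc(O)cc(/C(=C/c3ccc(O)cc3)c3cc(C=O)ccc3O)c2[C@@H]1c1cc(O)cc(O)c1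
F3 | step 3 | 1-[(1E)-3-bromoprop-1-en-1-yl]-3,5-dimethoxybenzene | COc1cc(/C=C/CBr)cc(OC)c1
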